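**Retrosynthetic overview**
1. Target 9 is cut at the aryl–C(=O) bond: the aldehyde carbon of 6 serves as an acyl-anion-type donor (nucleophilic acyl radical) toward ring carbon C5 of 2-bromo-1,4-benzoquinone 7. The addition is redox-neutral and gives the free bromohydroquinone ketone without protecting groups.
2. Aldehyde 6 comes from triol 5 by oxidation of its only primary alcohol.
3. Triol 5 comes from ene-diol 3 (Markovnikov hydration of the trisubstituted alkene), and 3 from (S)-linalool 1 (anti-Markovnikov hydration of the vinyl group).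
4. The single stereocentre is bought with 1 and never becomes a reaction centre.
5. No ring is built: the arene arrives as quinone 7 and is aromatised in the key step.

Assumption: (S)-(+)-linalool of at least 97 % ee and 2-bromo-1,4-benzoquinone are purchased; the optical purity of 1 is carried unchanged into 9, so it is checked by chiral GC before use.

**Step 1**
Reactants: 1 (S)-(+)-linalool
Product: 3 (3S)-3,7-dimethyloct-6-ene-1,3-diol, via B-alkyl-9-BBN adduct 2 (not isolated)
Conditions: 9-BBN (1.5 equiv), THF, 0 °C to rt; then 3 M NaOH, 30 % H2O2, 0 °C to rt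
Reagents that add atoms: hydrogen peroxide, OO
Why: Brown hydroboration–oxidation: bulky 9-BBN adds only to the monosubstituted vinyl group with boron on the terminal carbon and leaves the trisubstituted alkene alone, and oxidation of the C–B bond gives the primary alcohol; the carbinol centre is not involved and keeps its geometry.

**Step 2**
Reactants: 3 (3S)-3,7-dimethyloct-6-ene-1,3-diol
Product: 5 (3S)-3,7-dimethyloctane-1,3,7-triol, via tertiary silyl peroxide 4 (not isolated)
Conditions: Co(acac)2 (20 mol %), PhSiH3 (2.5 equiv), O2 (1 atm), THF, rt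
Reagents that add atoms: dioxygen, O=O
Why: Mukaiyama hydration: hydrogen-atom transfer from the Co–H species (formed from Co(acac)2 and PhSiH3) gives the tertiary radical (Markovnikov), which is trapped by O2 and reduced through 4 to the tertiary alcohol under neutral radical conditions, so the free 3-OH cannot cyclise onto C7 as it would under acid or mercury-salt activation; no stereocentre is made or touched.

**Step 3**
Reactants: 5 (3S)-3,7-dimethyloctane-1,3,7-triol
Product: 6 (3S)-3,7-dihydroxy-3,7-dimethyloctanal
Conditions: TEMPO (10 mol %), PhI(OAc)2 (1.1 equiv), CH2Cl2, rt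
Reagents that add atoms: none
Why: TEMPO/PhI(OAc)2 (oxoammonium) oxidation takes the only primary alcohol to the aldehyde without over-oxidation, the two tertiary alcohols cannot be oxidised, and the nearly neutral medium spares the dehydration-prone β-hydroxy aldehyde; the stereocentre is untouched.

**Step 4 (key step)**
Reactants: 6 (3S)-3,7-dihydroxy-3,7-dimethyloctanal; 7 2-bromo-1,4-benzoquinone
Product: 9 (3S)-1-(4-bromo-2,5-dihydroxyphenyl)-3,7-dihydroxy-3,7-dimethyloctan-1-one, via acyl dienone tautomer 8 (not isolated)
Conditions: hν (450 nm blue LEDs), 6 (1.5 equiv), 7 (1.0 equiv), t-BuOH/acetone 3:1, Ar, 20 °C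
Reagents that add atoms: none
Why: Proposed new method: the n,π* triplet of 7 abstracts the aldehydic hydrogen of 6 (its weakest C–H bond, since neither carbinol carbon carries a hydrogen), and the nucleophilic acyl radical, an acyl anion equivalent, adds to the electrophilic ring carbon C5 of 7 (β to the more electron-poor C1 carbonyl and remote from bromine, the position where HBr and other nucleophiles add to halo-quinones), after which hydrogen return and enolisation of 8 give the hydroquinone ketone with bromine para to the acyl group; the closest known reaction type is the Klinger photoacylation (photo-Friedel–Crafts acylation) of 1,4-benzoquinone with aldehydes, and the stereocentre is untouched.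

**Compound list**
1 | (S)-(+)-linalool, (3S)-3,7-dimethylocta-1,6-dien-3-ol | CC(C)=CCC[C@](C)(O)C=C | starting material
2 | 9-[(3R)-3-hydroxy-3,7-dimethyloct-6-en-1-yl]-9-borabicyclo[3.3.1]nonane (descriptor R only because boron lowers the CIP rank of that arm; geometry as in 1) | CC(C)=CCC[C@](C)(O)CCB1C2CCCC1CCC2 | intermediate
3 | (3S)-3,7-dimethyloct-6-ene-1,3-diol | CC(C)=CCC[C@](C)(O)CCO | intermediate
4 | (3S)-3,7-dimethyl-7-[(phenylsilyl)peroxy]octane-1,3-diol | CC(C)(OO[SiH2]c1ccccc1)CCC[C@](C)(O)CCO | intermediate
5 | (3S)-3,7-dimethyloctane-1,3,7-triol | CC(C)(O)CCC[C@](C)(O)CCO | intermediate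
6 | (3S)-3,7-dihydroxy-3,7-dimethyloctanal | CC(C)(O)CCC[C@](C)(O)CC=O | intermediate
7 | 2-bromo-1,4-benzoquinone | O=C1C=CC(=O)C(Br)=C1 | starting material
8 | 3-bromo-6-[(3S)-3,7-dihydroxy-3,7-dimethyloctanoyl]-4-hydroxycyclohexa-2,4-dien-1-one (both epimers at ring C6) | CC(C)(O)CCC[C@](C)(O)CC(=O)C1C=C(O)C(Br)=CC1=O | intermediate
9 | (3S)-1-(4-bromo-2,5-dihydroxyphenyl)-3,7-dihydroxy-3,7-dimethyloctan-1-one | CC(C)(O)CCC[C@](C)(O)CC(=O)c1cc(O)c(Br)cc1O | target

**Totals**
Total step count: 4. Longest linear sequence: 4 steps (1 → 3 → 5 → 6 → 9).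

**Steps most likely to fail, with fallbacks**

Step 4 (key photoacylation). The risks are attack of the acyl radical at C6 or C3 of 7 (regioisomers), O-acylation, and simple photoreduction of 7. The desired isomer is recognised by two aromatic singlets in the 1H NMR spectrum. The fallback sets out from 6 and comes back to the route at 9, and fixes the regiochemistry through a carbon–halogen bond. Commercial 2,5-dibromohydroquinone (Oc1cc(Br)c(O)cc1Br) is silylated with TBSCl and imidazole in DMF to 1,4-dibromo-2,5-bis(tert-butyldimethylsilyloxy)benzene F1. Aldehyde 6 is then coupled with F1 (3 equiv, excess recovered) under hydrogen-atom-transfer/nickel/photoredox conditions: Ir[dF(CF3)ppy]2(dtbbpy)PF6 (1 mol %), NiBr2(dme) with dtbbpy (10 mol %), quinuclidine, K2CO3, dioxane, blue LEDs. The acyl radical from 6 is captured by the aryl–Ni intermediate, so the ketone can form only at a former C–Br carbon, giving (3S)-1-[4-bromo-2,5-bis(tert-butyldimethylsilyloxy)phenyl]-3,7-dihydroxy-3,7-dimethyloctan-1-one F2. TBAF buffered with AcOH in THF at 0 °C removes both silyl groups and gives 9.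

Step 3 (oxidation to the free β-hydroxy aldehyde). The risks are dehydration to the enal, acetal formation with unreacted triol, and loss of the polar aldehyde on isolation. The fallback sets out from 5 and comes back at 9, carrying the tertiary hydroxyls masked through the key step. TESOTf and 2,6-lutidine in CH2Cl2 silylate all three hydroxyls to give (3S)-3,7-dimethyl-1,3,7-tris(triethylsilyloxy)octane F3. Swern conditions ((COCl)2, DMSO, then Et3N, −78 to −30 °C) convert the primary triethylsilyl ether selectively and directly into the aldehyde, giving (3S)-3,7-dimethyl-3,7-bis(triethylsilyloxy)octanal F4, which is far less prone to elimination and dissolves in benzene. Irradiation of F4 with 7 as in step 4 (benzene, 450 nm) gives, through the bis-silylated acyl dienone tautomer F5, (3S)-1-(4-bromo-2,5-dihydroxyphenyl)-3,7-dimethyl-3,7-bis(triethylsilyloxy)octan-1-one F6. HF·pyridine in THF/pyridine at 0 °C then gives 9.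

Step 2 (radical hydration). The risks are incomplete conversion, alkene reduction and silylated by-products. The fallback sets out from 3 and comes back at 5, replacing the radical hydration by a polar epoxide reduction. Buffered m-CPBA (NaHCO3, CH2Cl2, 0 °C) epoxidises the only alkene to (3S)-5-(3,3-dimethyloxiran-2-yl)-3-methylpentane-1,3-diol F7 (both epimers at the oxirane CH). The epoxide is kept away from acid, because the 3-OH otherwise cyclises onto it to a tetrahydrofuran. LiAlH4 in THF (0 °C to rt) delivers hydride to the less substituted oxirane carbon and gives triol 5.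

**Further compounds**
F1 | step 4 | 1,4-dibromo-2,5-bis(tert-butyldimethylsilyloxy)benzene | CC(C)(C)[Si](C)(C)Oc1cc(Br)c(O[Si](C)(C)C(C)(C)C)cc1Br
F2 | step 4 | (3S)-1-[4-bromo-2,5-bis(tert-butyldimethylsilyloxy)phenyl]-3,7-dihydroxy-3,7-dimethyloctan-1-one | CC(C)(O)CCC[C@](C)(O)CC(=O)c1cc(O[Si](C)(C)C(C)(C)C)c(Br)cc1O[Si](C)(C)C(C)(C)C
F3 | step 3 | (3S)-3,7-dimethyl-1,3,7-tris(triethylsilyloxy)octane | CC(C)(O[Si](CC)(CC)CC)CCC[C@](C)(O[Si](CC)(CC)CC)CCO[Si](CC)(CC)CC
F4 | step 3 | (3S)-3,7-dimethyl-3,7-bis(triethylsilyloxy)octanal | CC(C)(O[Si](CC)(CC)CC)CCC[C@](C)(O[Si](CC)(CC)CC)CC=O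
F5 | step 3 | 3-bromo-6-[(3S)-3,7-dimethyl-3,7-bis(triethylsilyloxy)octanoyl]-4-hydroxycyclohexa-2,4-dien-1-one (both epimers at ring C6) | CC(C)(O[Si](CC)(CC)CC)CCC[C@](C)(O[Si](CC)(CC)CC)CC(=O)C1C=C(O)C(Br)=CC1=O
F6 | step 3 | (3S)-1-(4-bromo-2,5-dihydroxyphenyl)-3,7-dimethyl-3,7-bis(triethylsilyloxy)octan-1-one | CC(C)(O[Si](CC)(CC)CC)CCC[C@](C)(O[Si](CC)(CC)CC)CC(=O)c1cc(O)c(Br)cc1O
F7 | step 2 | (3S)-5-(3,3-dimethyloxiran-2-yl)-3-methylpentane-1,3-diol (both epimers at the oxirane CH) | CC1(C)OC1CC[C@](C)(O)CCO
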